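**Read in molar.** Multiply each last E reading by its charge of E.

| setting | south | south-west | south-east | flask |
|---|---|---|---|---|
| E | 0.63 M | 0.99 M | 0.45 M | 0.45 M |
| D | 2.8 mol% | 2.8 mol% | 5.6 mol% | 2.8 mol% |
| remark | run made earlier | run made earlier | run made earlier |  |
| time |  |  |  | 15 min |

| run | time / min | Z / % | E / % |
|---|---|---|---|
| south | 1.33 | 38 | 64 |
| south | 2.50 | 48 | 50 |
| south | 4.00 | 55 | 44 |
| south | 8.00 | 62 | 36 |
| south | 15.0 | 60 | 37 |
| south-west | 1.33 | 59 | 43 |
| south-west | 4.00 | 73 | 25 |
| south-west | 8.00 | 74 | 24 |
| south-west | 10.0 | 78 | 26 |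
| south-west | 15.0 | 75 | 24 |
| south-east | 3.00 | 43 | 58 |
| south-east | 6.00 | 46 | 53 |
| south-east | 10.0 | 46 | 53 |
| south-east | 12.0 | 45 | 54 |
| south-east | 15.0 | 45 | 54 |

(each reading ± 1.5 percentage points)

- the average divides the monomer in chains by the number of chains begun, living and dead together
- the earlier runs do not show the number of chains; that part of a forecast is a guess

* average number of monomer units in a chain (chains begun, living or dead) at 15 min
* part of the E that has reacted at 15 min

South gives 0.233 M, south-west 0.238 M, south-east 0.243 M. The charges span a factor of 2.20, yet these three lie within 0.00990 M of each other. Take their mean, 0.238 M, and call it the floor: the cE at which E stops turning into Z on balance (the equilibrium monomer concentration).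

**Bench rule.** For a flask on its plateau, subtract floor over charged cE from one. This flask, charged at 0.45 M, gets 47.1% reacted.

**Its border.** The rule needs the plateau reached in time. South-east has the same cE and stands flat by 6.00 min. This flask has half of its D. Assume the time stretches inversely with D. That estimate puts the plateau at 12.0 min, and 15 min is 1.25 times that. So commit to the rule for c here. The earlier runs do not show the number of chains, so any dp is a guess.

**The forecast.** It gives 47% reacted and a dp of 17.5. Of the chain count it says: “This is a guess”.

**The result.** The flask gives 46.5% reacted, and a dp of 20.2, above the forecast's.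

    E + D → L + Z (k = 0.150 M⁻¹ s⁻¹)
    L → G (k = 0.00210 s⁻¹)
    Z + L → E + L, rate k3*[L] as long as [Z] is above zero (k = 0.210 s⁻¹)
    2 D → J (k = 1.20 M⁻¹ s⁻¹)
    E + L → Z + L, rate k5*[L]*[E] (k = 0.890 M⁻¹ s⁻¹)

**Floor again.** Left until 150 min, the flask stands at 47.0% reacted, against 47.1% from the floor. Now take a flask charged at 0.77 M of E, with the same loading of D and the same time. The floor gives 69.1% reacted. That flask stands at 69.2%.

All runs were generated by integration on assumed constants; the scatter is artificial.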